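What is left in the ash flask at 2.5 d is the question, so I ask what has stopped changing by then and what is still falling.

the same everywhere: starting material 0.10 M
- ash: first nucleophile 1.2 equiv; second nucleophile 1 equiv; the very flask that is asked about, followed so far
- alder: first nucleophile 1.2 equiv; second nucleophile 0.50 equiv; run made earlier
- flask: first nucleophile 1.20 equiv; second nucleophile 1.00 equiv; time 2.5 d

- ash (time / h: other capture product / %, target / %): 6.00: 5, 38; 12.0: 11, 31; 20.0: 5, 21; 25.0: 8, 15; 30.0: 11, 11
- alder (time / d: other capture product / %, target / %): 0.208: 2, 35; 0.625: 5, 27; 1.25: 4, 12; 1.67: 7, 8; 2.50: 4, 1

(each reading ± 1.5 percentage points)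

- the numbers in the tables scatter by 1.5 percentage points (one standard deviation)
- a reading or a percentage of target counts all its forms, free or not

- ratio of other capture product to target at 12 min
- ratio of other capture product to target at 2.5 d

The alder run has already reached 2.50 d, and its last 3 readings of other capture product scatter around 5.00% with no steady trend. Alder was charged 0.50 equiv of second nucleophile. So, taking the amount as proportional to the charge, with starting material and first nucleophile charged as in alder and ash, I read 10.0% as the capture plateau, the percent of other capture product that stands late per full equivalent of second nucleophile.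

But target is still falling in the ash run, from 31% at 12.0 h to 11% at 30.0 h. I read that as a half-life of 12.0 h, and if it holds up to 2.5 d, my estimate is 1.96% target. So I commit to a late ratio of 5.11.

The ratio read in the ash run is higher at 30.0 h than the 0.132 read at 6.00 h, so at 12 min I expect a value below that first reading.

The forecast puts the two ratios at 0.17 and 60, calling the first “the early selectivity”.

The ash flask gives 0.0652 and 5.72.

    starting material → intermediate (k = 0.00627 min⁻¹)
    intermediate → solvolysis product (k = 0.0143 min⁻¹)
    second nucleophile + intermediate → other capture product (k = 0.0192 L mol⁻¹ min⁻¹)
    starting material + target ⇌ idle adduct, settled at all times (K = 7.10 L mol⁻¹)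
    2 first nucleophile → homo dimer (k = 0.0146 L mol⁻¹ min⁻¹)
    first nucleophile + intermediate ⇌ target (K = 190 L mol⁻¹, k = 0.254 L mol⁻¹ min⁻¹)

At 2.5 d the ash flask holds 1.93% target and 11.0% other capture product, with starting material, the limiting reagent, at 0%. For the neighbour flask, charged 0.400 equiv of second nucleophile, the capture plateau of 10.0% read from alder gives 4.00%, and that neighbour holds 4.70% beside 2.12% target, a ratio of 2.21.

All runs stem from a simulated flask with constants of no real substance, and the scatter is random.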